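**Plan**
- Ring numbering used throughout: C1 = ketone carbon, C2=C3 = enone alkene, C4 = quaternary carbon with the acetoxy group and the C8 chain, C5 = carbon with the (Z)-pentenyl group.
- Retrosynthesis cuts: the acid goes back to a silyl-protected primary alcohol, the acetyl–O bond to a C4 tertiary alcohol, the C5–H bond to the C5–O bond of a C4/C5 oxirane, the C2=C3 π bond to CH2–CH2, the C4–O bond to oxygen transfer onto a C4=C5 alkene, then the C4–chain and C5–pentenyl bonds.
- Enabling feature: C4–O lies 1,3 to C1 across C5, so moving the ring alkene to C4=C5 and reducing C1 to a carbinol gives a 2,3-dialkylcyclopent-2-en-1-ol whose C1 hydroxyl can deliver oxygen to C4 of the cyclopentene ring.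
- Forward order: the carbocycle is bought as cyclopentane-1,3-dione; the pentenyl group is joined first, the C8 chain second (with carbonyl transposition); the oxirane is the only ring formed and is opened again after the C2=C3 alkene is in place.
- Stereochemistry: C1 carbinol (R) from a CBS reduction; C4 (S) from the hydroxyl-directed epoxidation; C5 (S) by equilibration of the enolisable centre; the (Z)-alkene is bought.

Key step: step 6

Assumption: the (5S) arrangement of the target (pentenyl trans to the C8 chain, cis to the C4 oxygen) is taken to be the more stable one at the enolisable C5 centre, as is usual for vicinal alkyl groups on a cyclopentanone.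

Step 1
Reactants: 1 cyclopentane-1,3-dione; 2 (Z)-1-bromopent-2-ene
Product: 3 2-[(Z)-pent-2-en-1-yl]cyclopentane-1,3-dione
Conditions: KOH (1.0 equiv), H2O, rt to 50 °C
Reagents that add atoms: none
Why: C-alkylation of the enolate of a cyclic 1,3-dione by SN2 attack on the primary allylic bromide attaches the pentenyl group at the future C5 with the (Z) geometry kept, and water as solvent favours C- over O-alkylation.

Step 2
Reactants: 3 2-[(Z)-pent-2-en-1-yl]cyclopentane-1,3-dione
Product: 4 3-methoxy-2-[(Z)-pent-2-en-1-yl]cyclopent-2-en-1-one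
Conditions: Me3SiCHN2 (hexanes), MeOH–toluene, 0 °C to rt
Reagents that add atoms: trimethylsilyldiazomethane, C[Si](C)(C)C=[N+]=[N-]
Why: O-methylation of the acidic enol of the 1,3-dione by the diazoalkane gives the vinylogous ester, and since the dione is symmetric only one enol ether can form.

Step 3
Reactants: 5 8-bromooctan-1-ol
Product: 6 [(8-bromooctyl)oxy](tert-butyl)dimethylsilane
Conditions: t-BuMe2SiCl, imidazole, CH2Cl2, 0 °C to rt
Reagents that add atoms: tert-butyldimethylsilyl chloride, CC(C)(C)[Si](C)(C)Cl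
Why: Imidazole-promoted silylation of a primary alcohol masks the future carboxyl carbon for the organometallic and redox steps that follow.

Step 4
Reactants: 6 [(8-bromooctyl)oxy](tert-butyl)dimethylsilane; 4 3-methoxy-2-[(Z)-pent-2-en-1-yl]cyclopent-2-en-1-one
Product: 9 3-{8-[(tert-butyldimethylsilyl)oxy]octyl}-2-[(Z)-pent-2-en-1-yl]cyclopent-2-en-1-one, via Grignard reagent 7 (not isolated), via bromomagnesium alkoxide adduct 8 (not isolated)
Conditions: 6, Mg, THF, 40 °C; then 4, THF, 0 °C to rt; then 1 M aq. HCl, 0 °C, 15 min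
Reagents that add atoms: water, O
Why: Stork–Danheiser alkylative carbonyl transposition, in which the Grignard reagent adds 1,2 to the vinylogous ester and cold dilute acid ionises the tertiary allylic alkoxide to a methoxy-stabilised allyl cation that takes up water at the methoxy-bearing carbon and loses methanol, so that the chain ends on C4 and the carbonyl on C1; the primary silyl ether should survive the brief cold acid treatment.

Step 5
Reactants: 9 3-{8-[(tert-butyldimethylsilyl)oxy]octyl}-2-[(Z)-pent-2-en-1-yl]cyclopent-2-en-1-one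
Product: 10 (1R)-3-{8-[(tert-butyldimethylsilyl)oxy]octyl}-2-[(Z)-pent-2-en-1-yl]cyclopent-2-en-1-ol
Conditions: (S)-Me-CBS catalyst [(3aS)-1-methyl-3,3-diphenyltetrahydro-1H,3H-pyrrolo[1,2-c][1,3,2]oxazaborole] (0.2 equiv), catecholborane, toluene, −78 to −40 °C; then MeOH, aq. NaOH wash
Reagents that add atoms: none
Why: Corey–Bakshi–Shibata reduction, in which the tetrasubstituted alkenyl arm acts as the large group and the ring CH2 as the small one, so the (S)-catalyst should deliver hydride to the face that gives the (1R)-carbinol, while catecholborane at low temperature does not hydroborate the isolated (Z)-alkene.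

Step 6
Reactants: 10 (1R)-3-{8-[(tert-butyldimethylsilyl)oxy]octyl}-2-[(Z)-pent-2-en-1-yl]cyclopent-2-en-1-ol
Product: 11 (1R,2R,5S)-5-{8-[(tert-butyldimethylsilyl)oxy]octyl}-1-[(Z)-pent-2-en-1-yl]-6-oxabicyclo[3.1.0]hexan-2-ol
Conditions: VO(acac)2 (5 mol %), t-BuOOH (1.2 equiv, in decane), CH2Cl2, 0 °C
Reagents that add atoms: tert-butyl hydroperoxide, CC(C)(C)OO
Why: t-BuOOH oxidises VO(acac)2 to a pentavalent vanadium species that takes up the C1 alkoxide of 10 and a tert-butylperoxide ligand, and the activated peroxide oxygen is then passed within this complex to the C4=C5 π bond in one concerted step. The closest known reaction type is the vanadium-catalysed, hydroxyl-directed epoxidation of cyclic allylic alcohols, which is established for tetrasubstituted cycloalkenols. The oxirane is the only ring closed, and it closes by a concerted [2+1] oxygen-atom transfer in which the C4–O and C5–O bonds form together on one face. Both new stereocentres, C4 and C5, are dictated by the (R)-carbinol at C1, because the metal-bound oxidant can reach only the face of the cyclopentene that carries the C1–O bond; this places the C4–O bond in the configuration of the target. The step needs full facial selectivity and selectivity for the ring alkene over the side-chain (Z)-alkene and over oxidation of the carbinol; the ring alkene is allylic to the hydroxyl and tetrasubstituted, hence held close to the metal and electron-rich, whereas the side-chain alkene is disubstituted and two carbons further from the hydroxyl, so a slight excess of oxidant at 0 °C should leave it untouched.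

Step 7
Reactants: 11 (1R,2R,5S)-5-{8-[(tert-butyldimethylsilyl)oxy]octyl}-1-[(Z)-pent-2-en-1-yl]-6-oxabicyclo[3.1.0]hexan-2-ol
Product: 12 (1S,5S)-5-{8-[(tert-butyldimethylsilyl)oxy]octyl}-1-[(Z)-pent-2-en-1-yl]-6-oxabicyclo[3.1.0]hexan-2-one
Conditions: Dess–Martin periodinane, pyridine, CH2Cl2, 0 °C to rt
Reagents that add atoms: none
Why: Dess–Martin oxidation of the secondary alcohol under pyridine buffering is mild enough for the acid-labile tetrasubstituted oxirane, and neither oxirane carbon is touched.

Step 8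
Reactants: 12 (1S,5S)-5-{8-[(tert-butyldimethylsilyl)oxy]octyl}-1-[(Z)-pent-2-en-1-yl]-6-oxabicyclo[3.1.0]hexan-2-one
Product: 14 (1S,5S)-5-{8-[(tert-butyldimethylsilyl)oxy]octyl}-1-[(Z)-pent-2-en-1-yl]-6-oxabicyclo[3.1.0]hex-3-en-2-one, via trimethylsilyl enol ether 13 (not isolated)
Conditions: Me3SiCl, LiN(SiMe3)2, THF, −78 °C; then Pd(OAc)2 (1.1 equiv), MeCN, rt
Reagents that add atoms: none
Why: Saegusa–Ito oxidation, in which the ketone can enolise only toward C2 because C5 is fully substituted, so a single silyl enol ether forms and Pd(OAc)2 turns it, through a divalent palladium enolate and β-hydride elimination of a C3 hydrogen, into the C2=C3 enone with the oxirane stereocentres unchanged.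

Step 9
Reactants: 14 (1S,5S)-5-{8-[(tert-butyldimethylsilyl)oxy]octyl}-1-[(Z)-pent-2-en-1-yl]-6-oxabicyclo[3.1.0]hex-3-en-2-one
Product: 16 (4S,5S)-4-hydroxy-4-{8-[(tert-butyldimethylsilyl)oxy]octyl}-5-[(Z)-pent-2-en-1-yl]cyclopent-2-en-1-one, via (4S,5R)-epimer 15 (not isolated)
Conditions: SmI2 (2.2 equiv), THF–MeOH, −90 °C, pH 7 buffer quench; then DBU (1,8-diazabicyclo[5.4.0]undec-7-ene, 0.1 equiv), CH2Cl2, 0 °C to rt
Reagents that add atoms: none
Why: SmI2 reductive cleavage of an α,β-epoxy ketone, in which two single-electron transfers to the carbonyl break the C5–O bond next to it and leave the C4–O bond and its configuration intact, methanol protonates the samarium dienolate at C5 before the enone can be reduced further, and, since this protonation need not favour one face, catalytic DBU should then equilibrate C5 through the cross-conjugated dienolate toward the (5S) isomer with the pentenyl group trans to the C8 chain; loss of hydroxide from that dienolate would give an antiaromatic cyclopentadienone and should not compete.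

Step 10
Reactants: 16 (4S,5S)-4-hydroxy-4-{8-[(tert-butyldimethylsilyl)oxy]octyl}-5-[(Z)-pent-2-en-1-yl]cyclopent-2-en-1-one
Product: 17 (1S,5S)-1-{8-[(tert-butyldimethylsilyl)oxy]octyl}-4-oxo-5-[(Z)-pent-2-en-1-yl]cyclopent-2-en-1-yl acetate
Conditions: Ac2O, DMAP (4-(dimethylamino)pyridine, 0.5 equiv), pyridine, CH2Cl2, rt
Reagents that add atoms: acetic anhydride, CC(=O)OC(C)=O
Why: DMAP-catalysed acylation is the standard way to esterify a hindered tertiary alcohol, and under the weak base pyridine the β-acetoxy ketone should not eliminate because loss of acetate would again give a cyclopentadienone; C4 and C5 are not touched.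

Step 11
Reactants: 17 (1S,5S)-1-{8-[(tert-butyldimethylsilyl)oxy]octyl}-4-oxo-5-[(Z)-pent-2-en-1-yl]cyclopent-2-en-1-yl acetate
Product: 18 (1S,5S)-1-(8-hydroxyoctyl)-4-oxo-5-[(Z)-pent-2-en-1-yl]cyclopent-2-en-1-yl acetate
Conditions: HF·pyridine, THF–pyridine, 0 °C to rt
Reagents that add atoms: none
Why: Fluoride cleavage of a primary silyl ether with buffered HF is chosen over basic fluoride sources so that the base-sensitive β-acetoxy enone and the C5 centre are left alone.

Step 12
Reactants: 18 (1S,5S)-1-(8-hydroxyoctyl)-4-oxo-5-[(Z)-pent-2-en-1-yl]cyclopent-2-en-1-yl acetate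
Product: 19 8-{(1S,5S)-1-acetoxy-4-oxo-5-[(Z)-pent-2-en-1-yl]cyclopent-2-en-1-yl}octanoic acid
Conditions: TEMPO (2,2,6,6-tetramethylpiperidin-1-oxyl, 20 mol %), PhI(OAc)2 (2.4 equiv), MeCN–H2O, rt
Reagents that add atoms: water, O
Why: Oxoammonium-mediated oxidation with PhI(OAc)2 as terminal oxidant takes the primary alcohol through the aldehyde and its hydrate to the acid without base or metal, leaving the enone, the tertiary acetate, the (Z)-alkene and both stereocentres intact.

**Compound list**
1 | cyclopentane-1,3-dione | O=C1CCC(=O)C1 | starting material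
2 | (Z)-1-bromopent-2-ene | CC/C=C\CBr | starting material
3 | 2-[(Z)-pent-2-en-1-yl]cyclopentane-1,3-dione | CC/C=C\CC1C(=O)CCC1=O | intermediate
4 | 3-methoxy-2-[(Z)-pent-2-en-1-yl]cyclopent-2-en-1-one | CC/C=C\CC1=C(OC)CCC1=O | intermediate
5 | 8-bromooctan-1-ol | OCCCCCCCCBr | starting material
6 | [(8-bromooctyl)oxy](tert-butyl)dimethylsilane | CC(C)(C)[Si](C)(C)OCCCCCCCCBr | intermediate
7 | {8-[(tert-butyldimethylsilyl)oxy]octyl}magnesium bromide (not isolated) | CC(C)(C)[Si](C)(C)OCCCCCCCC[Mg]Br | intermediate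
8 | bromomagnesium 1-{8-[(tert-butyldimethylsilyl)oxy]octyl}-3-methoxy-2-[(Z)-pent-2-en-1-yl]cyclopent-2-en-1-olate, racemic (not isolated) | CC/C=C\CC1=C(OC)CCC1(O[Mg]Br)CCCCCCCCO[Si](C)(C)C(C)(C)C | intermediate
9 | 3-{8-[(tert-butyldimethylsilyl)oxy]octyl}-2-[(Z)-pent-2-en-1-yl]cyclopent-2-en-1-one | CC/C=C\CC1=C(CCCCCCCCO[Si](C)(C)C(C)(C)C)CCC1=O | intermediate
10 | (1R)-3-{8-[(tert-butyldimethylsilyl)oxy]octyl}-2-[(Z)-pent-2-en-1-yl]cyclopent-2-en-1-ol | CC/C=C\CC1=C(CCCCCCCCO[Si](C)(C)C(C)(C)C)CC[C@H]1O | intermediate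
11 | (1R,2R,5S)-5-{8-[(tert-butyldimethylsilyl)oxy]octyl}-1-[(Z)-pent-2-en-1-yl]-6-oxabicyclo[3.1.0]hexan-2-ol (oxirane syn to the hydroxyl) | CC/C=C\C[C@]12O[C@@]1(CCCCCCCCO[Si](C)(C)C(C)(C)C)CC[C@H]2O | intermediate
12 | (1S,5S)-5-{8-[(tert-butyldimethylsilyl)oxy]octyl}-1-[(Z)-pent-2-en-1-yl]-6-oxabicyclo[3.1.0]hexan-2-one | CC/C=C\C[C@]12O[C@@]1(CCCCCCCCO[Si](C)(C)C(C)(C)C)CCC2=O | intermediate
13 | (1S,5S)-5-{8-[(tert-butyldimethylsilyl)oxy]octyl}-1-[(Z)-pent-2-en-1-yl]-2-[(trimethylsilyl)oxy]-6-oxabicyclo[3.1.0]hex-2-ene (not isolated) | CC/C=C\C[C@]12O[C@@]1(CCCCCCCCO[Si](C)(C)C(C)(C)C)CC=C2O[Si](C)(C)C | intermediate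
14 | (1S,5S)-5-{8-[(tert-butyldimethylsilyl)oxy]octyl}-1-[(Z)-pent-2-en-1-yl]-6-oxabicyclo[3.1.0]hex-3-en-2-one | CC/C=C\C[C@]12O[C@@]1(CCCCCCCCO[Si](C)(C)C(C)(C)C)C=CC2=O | intermediate
15 | (4S,5R)-4-hydroxy-4-{8-[(tert-butyldimethylsilyl)oxy]octyl}-5-[(Z)-pent-2-en-1-yl]cyclopent-2-en-1-one (not isolated) | CC/C=C\C[C@H]1C(=O)C=C[C@]1(CCCCCCCCO[Si](C)(C)C(C)(C)C)O | intermediate
16 | (4S,5S)-4-hydroxy-4-{8-[(tert-butyldimethylsilyl)oxy]octyl}-5-[(Z)-pent-2-en-1-yl]cyclopent-2-en-1-one | CC/C=C\C[C@@H]1C(=O)C=C[C@]1(CCCCCCCCO[Si](C)(C)C(C)(C)C)O | intermediate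
17 | (1S,5S)-1-{8-[(tert-butyldimethylsilyl)oxy]octyl}-4-oxo-5-[(Z)-pent-2-en-1-yl]cyclopent-2-en-1-yl acetate | CC/C=C\C[C@@H]1C(=O)C=C[C@]1(CCCCCCCCO[Si](C)(C)C(C)(C)C)OC(C)=O | intermediate
18 | (1S,5S)-1-(8-hydroxyoctyl)-4-oxo-5-[(Z)-pent-2-en-1-yl]cyclopent-2-en-1-yl acetate | CC/C=C\C[C@@H]1C(=O)C=C[C@]1(CCCCCCCCO)OC(C)=O | intermediate
19 | 8-{(1S,5S)-1-acetoxy-4-oxo-5-[(Z)-pent-2-en-1-yl]cyclopent-2-en-1-yl}octanoic acid | CC/C=C\C[C@@H]1C(=O)C=C[C@]1(CCCCCCCC(=O)O)OC(C)=O | target

**Step count**
Total: 12 steps. Longest linear sequence: 11 steps (steps 1, 2 and 4–12, from cyclopentane-1,3-dione); step 3 is a one-step side branch.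

**Steps most likely to fail**

Step 9. SmI2 may reduce the cross-conjugated enone (conjugate reduction or ketyl coupling) alongside the wanted C5–O cleavage. The fallback opens the oxirane before the C2=C3 alkene exists; it sets out from 12 and comes back at 16. Epoxy ketone 12 is treated with SmI2 in THF–MeOH at −90 °C, which should give (3S)-3-hydroxy-3-{8-[(tert-butyldimethylsilyl)oxy]octyl}-2-[(Z)-pent-2-en-1-yl]cyclopentan-1-one F1 as a mixture at the pentenyl-bearing carbon. To avoid dehydration it is silylated at once with LiN(SiMe3)2 (2.2 equiv) and Me3SiCl at −78 °C. The tertiary alkoxide and the kinetic enolate on the CH2 side are both trapped, giving the bis(trimethylsilyl) compound F2. Pd(OAc)2 in MeCN should then give the 4-(trimethylsilyloxy) enone F3. Citric acid in MeOH removes the trimethylsilyl ether, and the DBU equilibration of step 9 leads to 16.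

Step 10. Acylation of the hindered tertiary hydroxyl may be slow enough that base-induced loss of the C4 oxygen function or retro-aldol ring opening gains ground. The fallback moves the acetylation to the end and runs it without amine base; it sets out from 16 and comes back at 19. HF·pyridine converts 16 into (4S,5S)-4-hydroxy-4-(8-hydroxyoctyl)-5-[(Z)-pent-2-en-1-yl]cyclopent-2-en-1-one F4. TEMPO with PhI(OAc)2 in MeCN–H2O oxidises only the primary hydroxyl, giving 8-{(1S,5S)-1-hydroxy-4-oxo-5-[(Z)-pent-2-en-1-yl]cyclopent-2-en-1-yl}octanoic acid F5. Ac2O with catalytic Sc(OTf)3 in MeCN at −20 °C then acetylates the tertiary alcohol by electrophilic activation, with no silyl ether left to suffer. Aqueous work-up cleaves the mixed anhydride at the carboxyl group and gives 19.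

Step 1. O-alkylation and SN2′ attack may compete with C-alkylation, and the allylic bromide may partly lose its (Z) geometry. The fallback brings in the alkene as an alkyne; it sets out from 1 and comes back at 3. Dione 1 is alkylated under the same aqueous KOH conditions with commercial 1-bromopent-2-yne (CCC#CCBr), which has no alkene geometry to lose, giving 2-(pent-2-yn-1-yl)cyclopentane-1,3-dione F6. Semi-hydrogenation (H2, Pd/CaCO3 poisoned with Pb(OAc)2, quinoline, EtOAc) then sets the (Z)-alkene by syn addition and gives 3.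

**Further compounds**
F1 | step 9 | (3S)-3-hydroxy-3-{8-[(tert-butyldimethylsilyl)oxy]octyl}-2-[(Z)-pent-2-en-1-yl]cyclopentan-1-one (C2 epimers) | CC/C=C\CC1C(=O)CC[C@]1(CCCCCCCCO[Si](C)(C)C(C)(C)C)O
F2 | step 9 | tert-butyldimethyl{8-[(1S)-2-[(Z)-pent-2-en-1-yl]-1,3-bis(trimethylsilyloxy)cyclopent-3-en-1-yl]octyloxy}silane | CC/C=C\CC1C(O[Si](C)(C)C)=CC[C@]1(CCCCCCCCO[Si](C)(C)C(C)(C)C)O[Si](C)(C)C
F3 | step 9 | (4S)-4-{8-[(tert-butyldimethylsilyl)oxy]octyl}-5-[(Z)-pent-2-en-1-yl]-4-[(trimethylsilyl)oxy]cyclopent-2-en-1-one (C5 epimers) | CC/C=C\CC1C(=O)C=C[C@]1(CCCCCCCCO[Si](C)(C)C(C)(C)C)O[Si](C)(C)C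
F4 | step 10 | (4S,5S)-4-hydroxy-4-(8-hydroxyoctyl)-5-[(Z)-pent-2-en-1-yl]cyclopent-2-en-1-one | CC/C=C\C[C@@H]1C(=O)C=C[C@]1(CCCCCCCCO)O
F5 | step 10 | 8-{(1S,5S)-1-hydroxy-4-oxo-5-[(Z)-pent-2-en-1-yl]cyclopent-2-en-1-yl}octanoic acid | CC/C=C\C[C@@H]1C(=O)C=C[C@]1(CCCCCCCC(=O)O)O
F6 | step 1 | 2-(pent-2-yn-1-yl)cyclopentane-1,3-dione | CCC#CCC1C(=O)CCC1=O
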